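The constants used here were set for the occasion; the result is computed.

The reading falls at 6.0 h in the closed north-east flask and at the end of dosing in the south-west flask, while the two tanks run at steady state with average stays of 6.0 h and 30.0 h.

all flasks: capture agent 8.20 mM
- north-east: starting material 0.41 M; time 6.0 h; a closed flask charged with all of it at once and left for 6.0 h
- south-east: starting material 0.41 M; one stirred flow tank at steady state, fed with the mixture as stated, mean residence time 30.0 h
- south-west: starting material 0.41 M (fed, over 6.00 h); time 6.0 h; a stirred flask in which starting material is dosed at a steady rate over 6.00 h without added volume, worked up at 6.0 h
- north-west: starting material 0.41 M; a single well-mixed tank run continuously and read at steady state, 6.0 h in it on average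

    starting material → intermediate B (k1 = 1.65 × 10⁻⁵ s⁻¹)
    intermediate B → intermediate A (k2 = 6.40 × 10⁻⁵ s⁻¹)
    starting material → intermediate A (k3 = 3.49 × 10⁻⁵ s⁻¹)
    capture agent + intermediate C → trapped intermediate (k4 = 9.80 × 10⁻⁵ L mol⁻¹ s⁻¹)
    intermediate B ⇌ intermediate C (K5 = 2.5, k5 = 6.77 × 10⁻⁵ s⁻¹)
    intermediate A → target (k6 = 5.14 × 10⁻⁵ s⁻¹)

- the stated concentrations are those of everything mixed, before any reaction; amounts are the same in each set-up
- the feed brings no volume worth counting
- run time (north-east): 6.0 h

1. the set-up with the highest amount of target at the outlet or at the end, in percent of the starting material put in ("none" if the first two lie within 2 percentage points) (north-east / south-east / south-west / north-west / none)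
2. amount of target at the outlet or at the end, in percent of the starting material put in, north-east
3. amount of target at the outlet or at the end, in percent of the starting material put in, south-east
4. amount of target at the outlet or at the end, in percent of the starting material put in, south-west
5. amount of target at the outlet or at the end, in percent of the starting material put in, north-west

Starting material leaves by two first-order exits, one to intermediate B and one straight to intermediate A. Dividing the direct rate by the sum of both rates cancels c(starting material) and time, so 67.9% of what reacts takes the direct exit throughout the run. This direct share is the branching fraction of the flask. Starting material disappears at 0.185 h⁻¹, and intermediate A goes on to target at 0.185 h⁻¹, the same value.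

This reckoning draws the direct route in the north-east flask. c(target) leaves the origin with zero slope, since intermediate A has first to build up. Its knee, the steepest point, lies at 5.40 h, where direct intermediate A peaks at 25.0% of the charge. The reading comes just past that knee, so c(target) is still climbing hard. Direct intermediate A crosses c(starting material) at 7.96 h, later than the reading. The direct curve runs into a level of 67.9%, and any target above that level arrives through intermediate B. At the reading, 1.11 lifetimes have passed, which gives 20.7% of direct target. The reckoning stops there, short of the route through intermediate B.

The forecast gives 23.6% north-east, 64.9% south-east, 9.2% south-west and 22.5% north-west, and it picks south-east “because of its much longer residence time”. Its north-east figure stands above the direct part reckoned here, since it includes the route through intermediate B.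

The simulation gives 23.6% north-east, 64.9% south-east, 9.18% south-west and 22.5% north-west, so south-east is best.

South-east leads mainly through back-mixing and the longer stay: without them it gives 23.6%. In north-east, the direct share leaves 2.9 percentage points for the route through intermediate B. In the south-east tank, the two stages, loss of starting material and intermediate A to target, have the same constant, and each passes the fraction constant times stay over one plus that product, here 84.7%. Direct target is therefore the direct share times that fraction squared, 48.8%. The run with the step from intermediate B to intermediate A struck out gives 48.8%, and that step supplies a further 16 points.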